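**Remark:** Locants C7, C8, C9 and C1'–C9' are those of the neolignan name. Compounds 1, 2, 5 and 14 are taken as commercial. The route has not been run; every outcome below is an expectation.

## Retrosynthetic overview

1. The C7'=C8' bond and C9'–OH come last: Horner–Wadsworth–Emmons homologation of a C1' aldehyde (from a C1' nitrile), then ester reduction; no protecting groups.
2. The only ring that is made, the dihydrofuran O–C7–C8–C3'–C4', is closed in one flask from two monocyclic pieces: C4'–O by SNAr of a benzylic alkoxide on an aryl fluoride, then C3'–C8 by 5-exo-tet opening of an oxirane by the ortho-aryllithium.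
3. Enabling feature: O9 sits on the carbon next to C8, so C8–C9–O9 is carried as a terminal oxirane. Its C8–O bond is the leaving group, SN2 inversion at C8 turns an erythro epoxy alcohol into the trans-7,8 ring, and C9–OH is released. C1' is para to C4', so a nitrile there activates the C–F bond and later becomes the propenol chain.
4. Epoxy alcohol: vinyl addition to 3,4,5-trimethoxybenzaldehyde, then Sharpless kinetic-resolution epoxidation (fixes C7 and the oxirane carbon that becomes C8).
5. Arene: 4-amino-3-methoxybenzonitrile, ortho-iodination, Balz–Schiemann fluorination; both benzene rings are bought.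

Key step: step 5

## Route

Step 1
Reactants: 1 3,4,5-trimethoxybenzaldehyde; 2 vinylmagnesium bromide
Product: 3 rac-1-(3,4,5-trimethoxyphenyl)prop-2-en-1-ol
Conditions: THF, 0 °C; then H2O
Reagents that add atoms: vinylmagnesium bromide, C=C[Mg]Br
Why: Grignard 1,2-addition to an aryl aldehyde; the new carbinol centre is racemic and is resolved in step 2.

Step 2
Reactants: 3 rac-1-(3,4,5-trimethoxyphenyl)prop-2-en-1-ol
Product: 4 (S)-[(2R)-oxiran-2-yl](3,4,5-trimethoxyphenyl)methanol
Conditions: Ti(OiPr)4 (cat.), L-(+)-DIPT (cat.), t-BuOOH (about 0.5 equiv), 4 Å MS, CH2Cl2, −20 °C, stopped short of half conversion; unreacted (S)-3 removed by chromatography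
Reagents that add atoms: tert-butyl hydroperoxide, CC(C)(C)OO
Why: Sharpless kinetic resolution by asymmetric epoxidation: with L-(+)-DIPT the (R)-alcohol (aryl outranks vinyl, so the usual "S reacts fast" rule reads R here) is the fast enantiomer, and the Ti–tartrate delivers oxygen to one alkene face to set the (R)-oxirane carbon, giving the erythro epoxy alcohol.

Step 3
Reactants: 5 4-amino-3-methoxybenzonitrile
Product: 6 4-amino-3-iodo-5-methoxybenzonitrile
Conditions: NIS, TFA (cat.), MeCN, rt
Reagents that add atoms: N-iodosuccinimide, O=C1CCC(=O)N1I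
Why: Electrophilic aromatic iodination; the amino group directs to its only free ortho position.

Step 4
Reactants: 6 4-amino-3-iodo-5-methoxybenzonitrile
Product: 8 4-fluoro-3-iodo-5-methoxybenzonitrile, via diazonium tetrafluoroborate 7 (not isolated)
Conditions: NOBF4, MeCN, −20 to 0 °C; solvent exchanged to PhCl, 110 °C
Reagents that add atoms: nitrosonium tetrafluoroborate, N#[O+].F[B-](F)(F)F
Why: Balz–Schiemann reaction: diazotisation by NO+, then thermal loss of N2 from the aryldiazonium tetrafluoroborate with fluoride transfer from BF4−.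

Step 5
Reactants: 4 (S)-[(2R)-oxiran-2-yl](3,4,5-trimethoxyphenyl)methanol; 8 4-fluoro-3-iodo-5-methoxybenzonitrile
Product: 11 (2R,3S)-3-(hydroxymethyl)-7-methoxy-2-(3,4,5-trimethoxyphenyl)-2,3-dihydro-1-benzofuran-5-carbonitrile, via aryl ether 9 (not isolated), via aryllithium 10 (not isolated)
Conditions: 4 added to NaH, 15-crown-5 (cat.) and 8 in THF, 0 °C to rt; then Et2O, −100 °C, t-BuLi (2.0 equiv), to −78 °C; then H2O
Reagents that add atoms: none
Why: NaH turns 4 into its sodium alkoxide, which displaces fluoride at C4 of 8 by addition–elimination (Meisenheimer adduct stabilised by the para nitrile and the ortho iodine) and makes the aryl C–O bond of 9; t-BuLi at −100 °C then exchanges iodine for lithium faster than it adds to the nitrile (Parham conditions), and aryllithium 10 attacks the internal oxirane carbon from the rear, making the aryl C–C bond and releasing the C9 alkoxide. The closest known reactions are the SNAr etherification of 4-fluorobenzonitriles and the Parham cyclisation of o-lithiophenyl glycidyl ethers to 2,3-dihydrobenzofuran-3-ylmethanols. The dihydrofuran ring is closed in the 5-exo-tet mode, the breaking C–O bond lying outside the new ring. C2 (7R) is carried over unchanged from the carbinol carbon of 4 because no bond to it is broken; C3 (8S) is set by SN2 inversion of the (R)-oxirane carbon, so the erythro epoxy alcohol maps onto the trans-2,3 ring. The step needs O-arylation before any epoxide migration (aprotic medium, electrophile present while the alkoxide forms), exo rather than 6-endo opening (three-atom tether; no Mg or Cu salts, which could open the oxirane to a halohydrin or attack the terminal carbon through the metal) and exchange rather than nitrile addition (aryl iodide, two equivalents of t-BuLi, −100 °C).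

Step 6
Reactants: 11 (2R,3S)-3-(hydroxymethyl)-7-methoxy-2-(3,4,5-trimethoxyphenyl)-2,3-dihydro-1-benzofuran-5-carbonitrile
Product: 13 (2R,3S)-3-(hydroxymethyl)-7-methoxy-2-(3,4,5-trimethoxyphenyl)-2,3-dihydro-1-benzofuran-5-carbaldehyde, via aldimine 12 (not isolated)
Conditions: DIBAL-H (2.5 equiv), CH2Cl2, −78 to −40 °C; then aq. Rochelle salt, wet SiO2
Reagents that add atoms: water, O
Why: DIBAL half-reduction of an aryl nitrile to the N-alumino imine, hydrolysed on work-up to the aldehyde; one extra equivalent is consumed by the free hydroxyl, and the near-neutral work-up spares the acid-labile benzylic ether at C2.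

Step 7
Reactants: 13 (2R,3S)-3-(hydroxymethyl)-7-methoxy-2-(3,4,5-trimethoxyphenyl)-2,3-dihydro-1-benzofuran-5-carbaldehyde; 14 triethyl phosphonoacetate
Product: 15 ethyl (2E)-3-[(2R,3S)-3-(hydroxymethyl)-7-methoxy-2-(3,4,5-trimethoxyphenyl)-2,3-dihydro-1-benzofuran-5-yl]prop-2-enoate
Conditions: LiCl, DBU, MeCN, rt
Reagents that add atoms: triethyl phosphonoacetate, CCOC(=O)CP(=O)(OCC)OCC
Why: Horner–Wadsworth–Emmons olefination under Masamune–Roush conditions, E-selective with aryl aldehydes and mild enough for the free primary alcohol.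

Step 8
Reactants: 15 ethyl (2E)-3-[(2R,3S)-3-(hydroxymethyl)-7-methoxy-2-(3,4,5-trimethoxyphenyl)-2,3-dihydro-1-benzofuran-5-yl]prop-2-enoate
Product: 16 (-)-(7R,8S,7'E)-3,4,5,5'-tetramethoxy-4',7-epoxy-8,3'-neolign-7'-ene-9,9'-diol
Conditions: DIBAL-H (3.5 equiv), CH2Cl2, −78 °C; then aq. Rochelle salt
Reagents that add atoms: none
Why: DIBAL 1,2-reduction of the α,β-unsaturated ester to the E-allylic alcohol; the alkene geometry and both ring stereocentres are untouched.

## Compound list

1 | 3,4,5-trimethoxybenzaldehyde | COc1cc(C=O)cc(OC)c1OC | starting material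
2 | vinylmagnesium bromide | C=C[Mg]Br | starting material
3 | rac-1-(3,4,5-trimethoxyphenyl)prop-2-en-1-ol | COc1cc(C(O)C=C)cc(OC)c1OC | intermediate
4 | (S)-[(2R)-oxiran-2-yl](3,4,5-trimethoxyphenyl)methanol | COc1cc([C@H](O)[C@H]2CO2)cc(OC)c1OC | intermediate
5 | 4-amino-3-methoxybenzonitrile | COc1cc(C#N)ccc1N | starting material
6 | 4-amino-3-iodo-5-methoxybenzonitrile | COc1cc(C#N)cc(I)c1N | intermediate
7 | 4-cyano-2-iodo-6-methoxybenzenediazonium tetrafluoroborate | COc1cc(C#N)cc(I)c1[N+]#N.F[B-](F)(F)F | intermediate (not isolated)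
8 | 4-fluoro-3-iodo-5-methoxybenzonitrile | COc1cc(C#N)cc(I)c1F | intermediate
9 | 3-iodo-5-methoxy-4-{(S)-[(2R)-oxiran-2-yl](3,4,5-trimethoxyphenyl)methoxy}benzonitrile | COc1cc(C#N)cc(I)c1O[C@@H](c1cc(OC)c(OC)c(OC)c1)[C@H]1CO1 | intermediate (not isolated)
10 | {5-cyano-3-methoxy-2-{(S)-[(2R)-oxiran-2-yl](3,4,5-trimethoxyphenyl)methoxy}phenyl}lithium | COc1cc(C#N)cc([Li])c1O[C@@H](c1cc(OC)c(OC)c(OC)c1)[C@H]1CO1 | intermediate (not isolated)
11 | (2R,3S)-3-(hydroxymethyl)-7-methoxy-2-(3,4,5-trimethoxyphenyl)-2,3-dihydro-1-benzofuran-5-carbonitrile | COc1cc([C@@H]2Oc3c(OC)cc(C#N)cc3[C@H]2CO)cc(OC)c1OC | intermediate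
12 | [(2R,3S)-5-(iminomethyl)-7-methoxy-2-(3,4,5-trimethoxyphenyl)-2,3-dihydro-1-benzofuran-3-yl]methanol | COc1cc([C@@H]2Oc3c(OC)cc(C=N)cc3[C@H]2CO)cc(OC)c1OC | intermediate (not isolated)
13 | (2R,3S)-3-(hydroxymethyl)-7-methoxy-2-(3,4,5-trimethoxyphenyl)-2,3-dihydro-1-benzofuran-5-carbaldehyde | COc1cc([C@@H]2Oc3c(OC)cc(C=O)cc3[C@H]2CO)cc(OC)c1OC | intermediate
14 | triethyl phosphonoacetate | CCOC(=O)CP(=O)(OCC)OCC | starting material
15 | ethyl (2E)-3-[(2R,3S)-3-(hydroxymethyl)-7-methoxy-2-(3,4,5-trimethoxyphenyl)-2,3-dihydro-1-benzofuran-5-yl]prop-2-enoate | COc1cc([C@@H]2Oc3c(OC)cc(/C=C/C(=O)OCC)cc3[C@H]2CO)cc(OC)c1OC | intermediate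
16 | (-)-(7R,8S,7'E)-3,4,5,5'-tetramethoxy-4',7-epoxy-8,3'-neolign-7'-ene-9,9'-diol | COc1cc([C@@H]2Oc3c(OC)cc(/C=C/CO)cc3[C@H]2CO)cc(OC)c1OC | target

## Step count and risks

Total step count: 8. Longest linear sequence: 6 steps (1 → 3 → 4 → 11 → 13 → 15 → 16, or equally 5 → 6 → 8 → 11 → 13 → 15 → 16).

**Steps most likely to fail**

Step 5. Several processes may interfere:
- the oxirane may migrate along the chain through the alkoxide before O-arylation, so that the primary oxygen is arylated;
- substitution at the doubly ortho-substituted C–F carbon may be slow;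
- the aryllithium may add to a nitrile or abstract the benzylic C–H across the ether;
- the oxirane may open at its terminal carbon.

The fallback sets out from 1 and 8 and comes back at 11, replacing the anionic epoxide opening by a radical ring closure:
- Catalytic enantioselective vinylation of 1 (divinylzinc, chiral amino-alcohol catalyst of the series that delivers the R carbinol) should give (R)-1-(3,4,5-trimethoxyphenyl)prop-2-en-1-ol F1.
- Its sodium alkoxide has no oxirane to migrate and should displace fluoride from 8 (NaH, THF) to give 3-iodo-5-methoxy-4-{[(1R)-1-(3,4,5-trimethoxyphenyl)prop-2-en-1-yl]oxy}benzonitrile F2.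
- Aryl-radical 5-exo-trig cyclisation with TEMPO capture of the primary radical (Bu3SnH added slowly, TEMPO, benzene, 70 °C) should give (2R,3S)-7-methoxy-3-{[(2,2,6,6-tetramethylpiperidin-1-yl)oxy]methyl}-2-(3,4,5-trimethoxyphenyl)-2,3-dihydro-1-benzofuran-5-carbonitrile F3. The trans isomer is favoured by the chair-like transition state of a 4-substituted hexenyl radical, and any cis isomer would be removed by chromatography.
- Zn/AcOH should cleave the N–O bond to 11.

Step 4. Thermal fluorodediazoniation of a diazonium salt flanked by iodine and methoxy may be diverted to hydrodediazoniation or to capture of the aryl cation by solvent. The fallback sets out from 6 and comes back at 8: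
- Sandmeyer-type chlorodeamination (t-BuONO, CuCl2, MeCN, 65 °C) should give 4-chloro-3-iodo-5-methoxybenzonitrile F4.
- Halogen exchange with anhydrous Me4NF in DMF should replace only the chloride, which is para to the nitrile, and give 8.

Step 2. The two enantiomers of this electron-rich aryl vinyl carbinol may react at rates too close for a clean resolution. Oxygen transfer to the monosubstituted alkene may also be slow enough for titanium-induced ionisation of the benzylic carbinol to compete. The fallback sets out from 3 and comes back at 4, moving the enantioselection to the terminal epoxide: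
- Hydroxyl-directed epoxidation with VO(acac)2 (cat.) and t-BuOOH in CH2Cl2, erythro-selective for allylic alcohols without a cis substituent, should give rac-erythro-[oxiran-2-yl](3,4,5-trimethoxyphenyl)methanol F5.
- Hydrolytic kinetic resolution with (salen)Co(III)OAc (catalyst enantiomer chosen to hydrate the unwanted epoxide) and about half an equivalent of water should convert the unwanted enantiomer into (1R,2S)-1-(3,4,5-trimethoxyphenyl)propane-1,2,3-triol F6 and leave 4.

Further compounds
F1 | step 5 | (R)-1-(3,4,5-trimethoxyphenyl)prop-2-en-1-ol | COc1cc([C@H](O)C=C)cc(OC)c1OC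
F2 | step 5 | 3-iodo-5-methoxy-4-{[(1R)-1-(3,4,5-trimethoxyphenyl)prop-2-en-1-yl]oxy}benzonitrile | COc1cc(C#N)cc(I)c1O[C@@H](c1cc(OC)c(OC)c(OC)c1)C=C
F3 | step 5 | (2R,3S)-7-methoxy-3-{[(2,2,6,6-tetramethylpiperidin-1-yl)oxy]methyl}-2-(3,4,5-trimethoxyphenyl)-2,3-dihydro-1-benzofuran-5-carbonitrile | COc1cc([C@@H]2Oc3c(OC)cc(C#N)cc3[C@H]2CON2C(C)(C)CCCC2(C)C)cc(OC)c1OC
F4 | step 4 | 4-chloro-3-iodo-5-methoxybenzonitrile | COc1cc(C#N)cc(I)c1Cl
F5 | step 2 | rac-erythro-[oxiran-2-yl](3,4,5-trimethoxyphenyl)methanol (racemate, one enantiomer drawn) | COc1cc([C@H](O)[C@H]2CO2)cc(OC)c1OC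
F6 | step 2 | (1R,2S)-1-(3,4,5-trimethoxyphenyl)propane-1,2,3-triol | COc1cc([C@@H](O)[C@@H](O)CO)cc(OC)c1OC
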